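**Strategy.** The ring is cut at C1–C2. Read with C7 as a carboxyl and C2 as an ether carbinol, the array C7–C1(O)–C2–C3=C4 on the cyclohexene ring is a γ,δ-unsaturated α-oxy acid, the retron of an Ireland–Claisen shift. The precursor is a sugar δ-lactone whose ring carbinol carbon (future C4) carries an (E)-2-(PMB-oxy)vinyl group. Its silyl ketene acetal rearranges through a boat, forming C1–C2 and C3=C4, closing the carbocycle as the lactone opens and fixing quaternary C1. Since the lactone α-centre is erased on enolisation, the lactone is taken from D-glucose read backwards (C6 as carboxyl, C1 as vinyl carbon), so no centre has to be inverted.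

Key step: step 10

Remark on numbering: C1–C7 are target atoms (C1 quaternary carbinol, C2 ketone, C3=C4, C5 carbinol, C6 benzoate carbon, C7 exocyclic CH2); Glc-C1 to Glc-C6 are the glucose carbons. Mapping: C7 = Glc-C6, C1 = Glc-C5, C6 = Glc-C4, C5 = Glc-C3, C4 = Glc-C2, C3 = Glc-C1, C2 = ylide carbon.

Assumption: the Wittig step is expected to give E and Z enol ethers; the E isomer is drawn, and both should converge at ketone 24 because C2 is oxidised (the same holds for any epimerisation at the lactone α-carbon before step 10).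

Step 1
Reactants: 1 4-methoxybenzyl alcohol; 2 chloromethyl methyl sulfide
Product: 3 4-methoxybenzyl methylthiomethyl ether
Conditions: NaH, NaI (cat.), THF, 0 °C → rt
Reagents that add atoms: chloromethyl methyl sulfide (2), ClCSC
Why: Williamson etherification of the sodium alkoxide with the activated α-chloro sulfide should give the O,S-acetal, a stable store for the labile PMB chloromethyl ether.

Step 2
Reactants: 3 4-methoxybenzyl methylthiomethyl ether
Product: 5 [(4-methoxybenzyloxy)methyl]triphenylphosphonium chloride, via 4-methoxybenzyl chloromethyl ether 4 (not isolated)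
Conditions: SO2Cl2, CH2Cl2, −78 °C; evaporate; PPh3, PhMe, rt
Reagents that add atoms: sulfuryl chloride, O=S(=O)(Cl)Cl; triphenylphosphine, c1ccc(cc1)P(c1ccccc1)c1ccccc1
Why: Chlorinolysis of the methylthiomethyl ether should release the α-chloro ether, which quaternises triphenylphosphine by SN2 alkylation to the Wittig salt.

Step 3
Reactants: 6 1,2:5,6-di-O-isopropylidene-α-D-glucofuranose (commercial bis-acetonide of D-glucose)
Product: 7 1,2:5,6-di-O-isopropylidene-3-O-triisopropylsilyl-α-D-glucofuranose
Conditions: TIPSOTf, 2,6-lutidine, CH2Cl2, 0 °C → rt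
Reagents that add atoms: triisopropylsilyl trifluoromethanesulfonate, CC(C)[Si](OS(=O)(=O)C(F)(F)F)(C(C)C)C(C)C
Why: Silyl triflate O-silylation of the only free hydroxyl (Glc-O3, future C5–OH) installs an acid-tolerant, migration-resistant group that stays until the last step.

Step 4
Reactants: 7 1,2:5,6-di-O-isopropylidene-3-O-triisopropylsilyl-α-D-glucofuranose
Product: 8 1,2-O-isopropylidene-3-O-triisopropylsilyl-α-D-glucofuranose
Conditions: 70% aq. AcOH, rt
Reagents that add atoms: none
Why: Selective acetal hydrolysis should work because the terminal 5,6-dioxolane cleaves much faster than the cis-fused anomeric 1,2-acetonide.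

Step 5
Reactants: 8 1,2-O-isopropylidene-3-O-triisopropylsilyl-α-D-glucofuranose
Product: 9 1,2-O-isopropylidene-3-O-triisopropylsilyl-α-D-glucofuranuronic acid
Conditions: TEMPO (cat.), PhI(OAc)2, MeCN/H2O 1:1, rt
Reagents that add atoms: water, O
Why: Oxoammonium (TEMPO) oxidation is selective for the primary alcohol and should carry it through the aldehyde hydrate to the acid (future C7), leaving the secondary Glc-O5–H untouched.

Step 6
Reactants: 9 1,2-O-isopropylidene-3-O-triisopropylsilyl-α-D-glucofuranuronic acid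
Product: 10 methyl 1,2-O-isopropylidene-3-O-triisopropylsilyl-α-D-glucofuranuronate
Conditions: MeI, KHCO3, DMF, rt
Reagents that add atoms: iodomethane, CI
Why: SN2 alkylation of the carboxylate should give the methyl ester without etherifying the α-hydroxyl.

Step 7
Reactants: 10 methyl 1,2-O-isopropylidene-3-O-triisopropylsilyl-α-D-glucofuranuronate
Product: 11 methyl 3-O-triisopropylsilyl-D-glucopyranuronate (lactol; anomers; in equilibrium with the furanose form)
Conditions: TFA/H2O 9:1, 0 °C → rt
Reagents that add atoms: none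
Why: Acid hydrolysis of the anomeric acetonide should unmask the lactol together with Glc-O2–H (the future lactone oxygen), while the TIPS ether and methyl ester tolerate the short exposure.

Step 8
Reactants: 11 methyl 3-O-triisopropylsilyl-D-glucopyranuronate; 5 [(4-methoxybenzyloxy)methyl]triphenylphosphonium chloride
Product: 14 (E)-6-deoxy-7-O-(4-methoxybenzyl)-4-O-triisopropylsilyl-L-gulo-hept-6-enono-1,5-lactone, via phosphonium ylide 12 (not isolated), via open-chain hydroxy ester 13 (not isolated)
Conditions: 5 (4.5 equiv), KHMDS, THF, 0 °C; add 11, −78 °C → rt; aq. NH4Cl; then DBU (cat.), PhMe, rt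
Reagents that add atoms: [(4-methoxybenzyloxy)methyl]triphenylphosphonium chloride (5), COc1ccc(COC[P+](c2ccccc2)(c2ccccc2)c2ccccc2)cc1.[Cl-]
Why: Wittig olefination of the ring-opened lactol should install the PMB enol ether (the α-alkoxide protects the aldehyde α-centre from epimerisation), and the freed Glc-O2–H then closes the δ-lactone on the methyl ester by 6-exo-trig transesterification, the only lactone size open to the substrate.

Step 9
Reactants: 14 (E)-6-deoxy-7-O-(4-methoxybenzyl)-4-O-triisopropylsilyl-L-gulo-hept-6-enono-1,5-lactone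
Product: 15 (E)-6-deoxy-7-O-(4-methoxybenzyl)-2,3-di-O-triethylsilyl-4-O-triisopropylsilyl-L-gulo-hept-6-enono-1,5-lactone
Conditions: TESCl, imidazole, DMAP (cat.), DMF, 0 °C → rt
Reagents that add atoms: chlorotriethylsilane, CC[Si](Cl)(CC)CC
Why: Base-mediated silylation should cap the α- and β-hydroxyls as TES ethers (removed together later) without exposing the acid-sensitive alkoxyallyl lactone to acid.

Step 10
Reactants: 15 (E)-6-deoxy-7-O-(4-methoxybenzyl)-2,3-di-O-triethylsilyl-4-O-triisopropylsilyl-L-gulo-hept-6-enono-1,5-lactone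
Product: 18 2-(4-methoxybenzyloxy)-1,6-bis(triethylsilyloxy)-5-(triisopropylsilyloxy)cyclohex-3-ene-1-carboxylic acid, via silyl ketene acetal 16 (not isolated), via trimethylsilyl ester 17 (not isolated)
Conditions: TMSCl–Et3N, LDA, THF, −78 °C → rt (in-situ quench); PhMe, 80 °C; aq. citric acid
Reagents that add atoms: none
Why: Deprotonation of 15 with TMSCl already present should trap the lactone enolate at once as the endocyclic silyl ketene acetal 16, outrunning β-elimination of the neighbouring silyloxy group; on warming, 16 undergoes a suprafacial [3,3]-sigmatropic shift in which the enol-ether terminus (future C2) bonds to the ketene-acetal carbon (future C1) while the ring C–O bond breaks and C3=C4 forms. The closest known reaction is the Ireland–Claisen ring contraction of 6-alkenyl δ-lactones, and the donor PMB-oxy group on the reacting alkene terminus is expected to accelerate it. The cyclohexene is closed in a concerted pericyclic lactone-to-carbocycle contraction, and because the allyl unit hangs from the ring carbinol carbon only a boat, bicyclo[2.2.2]octane-like transition state is available. The new quaternary centre C1 is controlled by the carbinol stereocentre that is consumed (future C4): bonding must occur on the lactone face that carries the vinyl group, which places C7 cis to the C6 oxygen and trans to the C5 oxygen, so the C1 oxygen ends trans to the C6 oxygen. The C2 ether centre follows from the enol-ether geometry (E gives OPMB cis to C7) and is erased later by oxidation. The selectivity needed is facial selectivity at C1, and the tether secures it because the opposite face cannot be reached intramolecularly.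

Step 11
Reactants: 18 2-(4-methoxybenzyloxy)-1,6-bis(triethylsilyloxy)-5-(triisopropylsilyloxy)cyclohex-3-ene-1-carboxylic acid
Product: 20 1-(hydroxymethyl)-2-(4-methoxybenzyloxy)-5-(triisopropylsilyloxy)cyclohex-3-ene-1,6-diol, via bis-TES primary alcohol 19 (not isolated)
Conditions: LiAlH4, THF, 0 → 40 °C; aq. NaOH work-up; then CSA (cat.), MeOH, 0 °C → rt
Reagents that add atoms: none
Why: Hydride reduction should take the acid to the C7 alcohol, and acid methanolysis then strips both TES ethers (wherever they sit after any O→O migration) while the TIPS and PMB ethers survive both operations.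

Step 12
Reactants: 20 1-(hydroxymethyl)-2-(4-methoxybenzyloxy)-5-(triisopropylsilyloxy)cyclohex-3-ene-1,6-diol; 21 benzoyl chloride
Product: 22 [6-(benzoyloxy)-1-hydroxy-2-(4-methoxybenzyloxy)-5-(triisopropylsilyloxy)cyclohex-3-en-1-yl]methyl benzoate
Conditions: BzCl (2.4 equiv), pyridine, DMAP (cat.), CH2Cl2, 0 °C → rt
Reagents that add atoms: benzoyl chloride (21), O=C(Cl)c1ccccc1
Why: DMAP-catalysed acylation should esterify the primary C7 and secondary C6 hydroxyls, whereas the tertiary C1 hydroxyl is too hindered to react.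

Step 13
Reactants: 22 [6-(benzoyloxy)-1-hydroxy-2-(4-methoxybenzyloxy)-5-(triisopropylsilyloxy)cyclohex-3-en-1-yl]methyl benzoate
Product: 23 [6-(benzoyloxy)-1,2-dihydroxy-5-(triisopropylsilyloxy)cyclohex-3-en-1-yl]methyl benzoate
Conditions: DDQ, CH2Cl2/pH 7 buffer 10:1, 0 °C
Reagents that add atoms: none
Why: Oxidative PMB cleavage through the benzylic oxocarbenium ion, trapped by water, should free the allylic C2 hydroxyl without touching the benzoates, TIPS ether or alkene.

Step 14
Reactants: 23 [6-(benzoyloxy)-1,2-dihydroxy-5-(triisopropylsilyloxy)cyclohex-3-en-1-yl]methyl benzoate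
Product: 24 [6-(benzoyloxy)-1-hydroxy-2-oxo-5-(triisopropylsilyloxy)cyclohex-3-en-1-yl]methyl benzoate
Conditions: Dess–Martin periodinane, pyridine, CH2Cl2, 0 °C → rt
Reagents that add atoms: none
Why: Dess–Martin oxidation should convert the secondary allylic alcohol into the enone; the neighbouring tertiary alcohol cannot be oxidised and glycol cleavage is not typical of this reagent.

Step 15
Reactants: 24 [6-(benzoyloxy)-1-hydroxy-2-oxo-5-(triisopropylsilyloxy)cyclohex-3-en-1-yl]methyl benzoate
Product: 25 [(1R,5R,6S)-6-(benzoyloxy)-1,5-dihydroxy-2-oxocyclohex-3-en-1-yl]methyl benzoate (CNP0212960.1)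
Conditions: HF·pyridine, pyridine, THF, 0 °C → rt
Reagents that add atoms: none
Why: Fluoride-assisted desilylation under buffered, weakly acidic conditions should remove the secondary TIPS ether without benzoate migration or elimination of the γ-oxygen.

**Compound list**

1 | 4-methoxybenzyl alcohol | COc1ccc(CO)cc1 | starting material
2 | chloromethyl methyl sulfide | ClCSC | starting material
3 | 4-methoxybenzyl methylthiomethyl ether | COc1ccc(COCSC)cc1 | intermediate
4 | 4-methoxybenzyl chloromethyl ether | COc1ccc(COCCl)cc1 | intermediate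
5 | [(4-methoxybenzyloxy)methyl]triphenylphosphonium chloride | COc1ccc(COC[P+](c2ccccc2)(c2ccccc2)c2ccccc2)cc1.[Cl-] | intermediate
6 | 1,2:5,6-di-O-isopropylidene-α-D-glucofuranose | CC1(C)O[C@H]2[C@@H](O1)O[C@H]([C@H]3COC(C)(C)O3)[C@@H]2O | starting material
7 | 1,2:5,6-di-O-isopropylidene-3-O-triisopropylsilyl-α-D-glucofuranose | CC1(C)O[C@H]2[C@@H](O1)O[C@H]([C@H]3COC(C)(C)O3)[C@@H]2O[Si](C(C)C)(C(C)C)C(C)C | intermediate
8 | 1,2-O-isopropylidene-3-O-triisopropylsilyl-α-D-glucofuranose | CC1(C)O[C@H]2[C@@H](O1)O[C@H]([C@H](O)CO)[C@@H]2O[Si](C(C)C)(C(C)C)C(C)C | intermediate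
9 | 1,2-O-isopropylidene-3-O-triisopropylsilyl-α-D-glucofuranuronic acid | CC1(C)O[C@H]2[C@@H](O1)O[C@H]([C@H](O)C(=O)O)[C@@H]2O[Si](C(C)C)(C(C)C)C(C)C | intermediate
10 | methyl 1,2-O-isopropylidene-3-O-triisopropylsilyl-α-D-glucofuranuronate | CC1(C)O[C@H]2[C@@H](O1)O[C@H]([C@H](O)C(=O)OC)[C@@H]2O[Si](C(C)C)(C(C)C)C(C)C | intermediate
11 | methyl 3-O-triisopropylsilyl-D-glucopyranuronate (lactol, anomers) | COC(=O)[C@H]1OC(O)[C@H](O)[C@@H](O[Si](C(C)C)(C(C)C)C(C)C)[C@@H]1O | intermediate
12 | [(4-methoxybenzyloxy)methylene]triphenylphosphorane | COc1ccc(COC=P(c2ccccc2)(c2ccccc2)c2ccccc2)cc1 | intermediate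
13 | methyl (E)-6-deoxy-7-O-(4-methoxybenzyl)-4-O-triisopropylsilyl-L-gulo-hept-6-enonate | COC(=O)[C@@H](O)[C@@H](O)[C@H](O[Si](C(C)C)(C(C)C)C(C)C)[C@@H](O)/C=C/OCc1ccc(OC)cc1 | intermediate
14 | (E)-6-deoxy-7-O-(4-methoxybenzyl)-4-O-triisopropylsilyl-L-gulo-hept-6-enono-1,5-lactone | O=C1[C@@H](O)[C@@H](O)[C@H](O[Si](C(C)C)(C(C)C)C(C)C)[C@H](/C=C/OCc2ccc(OC)cc2)O1 | intermediate
15 | (E)-6-deoxy-7-O-(4-methoxybenzyl)-2,3-di-O-triethylsilyl-4-O-triisopropylsilyl-L-gulo-hept-6-enono-1,5-lactone (key-step precursor) | O=C1[C@@H](O[Si](CC)(CC)CC)[C@@H](O[Si](CC)(CC)CC)[C@H](O[Si](C(C)C)(C(C)C)C(C)C)[C@H](/C=C/OCc2ccc(OC)cc2)O1 | intermediate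
16 | endocyclic trimethylsilyl ketene acetal of 15 | C[Si](C)(C)OC1=C(O[Si](CC)(CC)CC)[C@@H](O[Si](CC)(CC)CC)[C@H](O[Si](C(C)C)(C(C)C)C(C)C)[C@H](/C=C/OCc2ccc(OC)cc2)O1 | intermediate
17 | trimethylsilyl ester of 18 | C[Si](C)(C)OC(=O)[C@]1(O[Si](CC)(CC)CC)[C@H](OCc2ccc(OC)cc2)C=C[C@@H](O[Si](C(C)C)(C(C)C)C(C)C)[C@@H]1O[Si](CC)(CC)CC | intermediate
18 | 2-(4-methoxybenzyloxy)-1,6-bis(triethylsilyloxy)-5-(triisopropylsilyloxy)cyclohex-3-ene-1-carboxylic acid (key-step product) | OC(=O)[C@]1(O[Si](CC)(CC)CC)[C@H](OCc2ccc(OC)cc2)C=C[C@@H](O[Si](C(C)C)(C(C)C)C(C)C)[C@@H]1O[Si](CC)(CC)CC | intermediate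
19 | [2-(4-methoxybenzyloxy)-1,6-bis(triethylsilyloxy)-5-(triisopropylsilyloxy)cyclohex-3-en-1-yl]methanol | OC[C@]1(O[Si](CC)(CC)CC)[C@H](OCc2ccc(OC)cc2)C=C[C@@H](O[Si](C(C)C)(C(C)C)C(C)C)[C@@H]1O[Si](CC)(CC)CC | intermediate
20 | 1-(hydroxymethyl)-2-(4-methoxybenzyloxy)-5-(triisopropylsilyloxy)cyclohex-3-ene-1,6-diol | OC[C@]1(O)[C@H](OCc2ccc(OC)cc2)C=C[C@@H](O[Si](C(C)C)(C(C)C)C(C)C)[C@@H]1O | intermediate
21 | benzoyl chloride | O=C(Cl)c1ccccc1 | starting material
22 | [6-(benzoyloxy)-1-hydroxy-2-(4-methoxybenzyloxy)-5-(triisopropylsilyloxy)cyclohex-3-en-1-yl]methyl benzoate | O=C(OC[C@]1(O)[C@H](OCc2ccc(OC)cc2)C=C[C@@H](O[Si](C(C)C)(C(C)C)C(C)C)[C@@H]1OC(=O)c1ccccc1)c1ccccc1 | intermediate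
23 | [6-(benzoyloxy)-1,2-dihydroxy-5-(triisopropylsilyloxy)cyclohex-3-en-1-yl]methyl benzoate | O=C(OC[C@]1(O)[C@H](O)C=C[C@@H](O[Si](C(C)C)(C(C)C)C(C)C)[C@@H]1OC(=O)c1ccccc1)c1ccccc1 | intermediate
24 | [6-(benzoyloxy)-1-hydroxy-2-oxo-5-(triisopropylsilyloxy)cyclohex-3-en-1-yl]methyl benzoate | O=C(OC[C@]1(O)C(=O)C=C[C@@H](O[Si](C(C)C)(C(C)C)C(C)C)[C@@H]1OC(=O)c1ccccc1)c1ccccc1 | intermediate
25 | [(1R,5R,6S)-6-(benzoyloxy)-1,5-dihydroxy-2-oxocyclohex-3-en-1-yl]methyl benzoate | O=C(OC[C@]1(O)C(=O)C=C[C@@H](O)[C@@H]1OC(=O)c1ccccc1)c1ccccc1 | target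

**Totals.** Total step count: 15 (13 in the main line, 2 for the Wittig salt). Longest linear sequence: 13 steps (6 → 25, steps 3–15).

**Steps most likely to fail**

1. Step 10 (key step). The lactone enolate may expel the β-silyloxy group before it is silylated, or the crowded boat may be reached too slowly, so that the ketene acetal decomposes. The fallback removes the leaving group from the mechanism instead of racing it. It sets out from diol lactone 14: one equivalent of TESCl/imidazole at low temperature should silylate the more acidic, less hindered α-hydroxyl to give the 2-O-triethylsilyl lactone F4. Two equivalents of LDA then give the β-alkoxide enolate dianion, in which the β-oxygen cannot leave (dianionic ester-enolate Claisen; TMSCl added only after enolisation). After warming and acidic work-up this should give the hydroxy acid F5. LiAlH4 reduction gives the mono-TES alcohol F6, and acid methanolysis as in step 11 returns to the route at triol 20.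

2. Step 8. The polyanionic lactol may olefinate sluggishly, and the alkoxides set free next to the silyl ether may cause silyl migration or decomposition. The fallback olefinates a discrete aldehyde that carries no free hydroxyl. It sets out from lactol 11: EtSH with BF3·OEt2 should give the open-chain diethyl dithioacetal, which lactonises under the same acid to the dithioacetal lactone F1. TESCl/imidazole gives the bis-TES dithioacetal lactone F2, and I2/NaHCO3 in aqueous acetone unmasks the lactone aldehyde F3. Wittig reaction of F3 with 1.1 equivalents of ylide 12 at −78 °C returns to the route at 15.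

3. Step 11. Hydride delivery to the neopentyl, α-quaternary carboxylate may stall, and forcing conditions may strip or scramble silyl ethers before reduction is complete. The fallback activates the carboxyl as an ester. It sets out from acid 18: TMSCHN2 in MeOH/PhMe gives the methyl ester F7, and DIBAL-H at −78 → 0 °C reduces it to the primary alcohol, returning to the route at 19, which is desilylated as before.

Further compounds

F1 | step 8 | 4-O-triisopropylsilyl-L-gulurono-1,5-lactone 6-(diethyl dithioacetal) | O=C1[C@@H](O)[C@@H](O)[C@H](O[Si](C(C)C)(C(C)C)C(C)C)[C@H](C(SCC)SCC)O1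
F2 | step 8 | 2,3-di-O-triethylsilyl-4-O-triisopropylsilyl-L-gulurono-1,5-lactone 6-(diethyl dithioacetal) | O=C1[C@@H](O[Si](CC)(CC)CC)[C@@H](O[Si](CC)(CC)CC)[C@H](O[Si](C(C)C)(C(C)C)C(C)C)[C@H](C(SCC)SCC)O1
F3 | step 8 | 2,3-di-O-triethylsilyl-4-O-triisopropylsilyl-L-gulurono-1,5-lactone (6-aldehyde) | O=C1[C@@H](O[Si](CC)(CC)CC)[C@@H](O[Si](CC)(CC)CC)[C@H](O[Si](C(C)C)(C(C)C)C(C)C)[C@H](C=O)O1
F4 | step 10 | (E)-6-deoxy-7-O-(4-methoxybenzyl)-2-O-triethylsilyl-4-O-triisopropylsilyl-L-gulo-hept-6-enono-1,5-lactone | O=C1[C@@H](O[Si](CC)(CC)CC)[C@@H](O)[C@H](O[Si](C(C)C)(C(C)C)C(C)C)[C@H](/C=C/OCc2ccc(OC)cc2)O1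
F5 | step 10 | 6-hydroxy-2-(4-methoxybenzyloxy)-1-(triethylsilyloxy)-5-(triisopropylsilyloxy)cyclohex-3-ene-1-carboxylic acid | OC(=O)[C@]1(O[Si](CC)(CC)CC)[C@H](OCc2ccc(OC)cc2)C=C[C@@H](O[Si](C(C)C)(C(C)C)C(C)C)[C@@H]1O
F6 | step 10 | 2-(hydroxymethyl)-3-(4-methoxybenzyloxy)-2-(triethylsilyloxy)-6-(triisopropylsilyloxy)cyclohex-4-en-1-ol | OC[C@]1(O[Si](CC)(CC)CC)[C@H](OCc2ccc(OC)cc2)C=C[C@@H](O[Si](C(C)C)(C(C)C)C(C)C)[C@@H]1O
F7 | step 11 | methyl 2-(4-methoxybenzyloxy)-1,6-bis(triethylsilyloxy)-5-(triisopropylsilyloxy)cyclohex-3-ene-1-carboxylate | COC(=O)[C@]1(O[Si](CC)(CC)CC)[C@H](OCc2ccc(OC)cc2)C=C[C@@H](O[Si](C(C)C)(C(C)C)C(C)C)[C@@H]1O[Si](CC)(CC)CC
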